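## Retrosynthetic overview
1. All three O-heterocycles are opened at once (lactone C1–O2 and both ketal bonds at C5''). This leads to the open-chain seco acid 2-(1,8,14-trihydroxy-11-oxopentadecyl)-4,6-dimethoxybenzoic acid, the presumed last acyclic biosynthetic intermediate.
2. The seco acid is cut into CO2 (C1) and an aryl bromide. Its γ,γ'-dihydroxy ketone is cut into acetone (as the N,N-dimethylhydrazone, a twofold α-nucleophile supplying C4''–C5''–C9''), (S)-propylene oxide and a terminal (S)-epoxide.
3. The bromoaryl carbinol/epoxide is cut at C3–C1'. This bond comes from catalytic enantioselective addition of the dialkylzinc from (S)-1,2-epoxy-7-octene to 2-bromo-3,5-dimethoxybenzaldehyde.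
4. Ring order: the benzene ring is bought. The γ-lactone, the first tetrahydrofuran (hemiketal) and the second tetrahydrofuran (spiroketal) all close in the last flask on acidification.

Assumption: operations run in one flask without isolation count as one step, returning the crude HPLC fraction of the spiro epimer to acid counts as part of the last step, and the acid-labile spiro centre C5'' is taken to equilibrate to about 1:1 (E,E)/(Z,Z).

## Route

Step 1
Reactants: 1 3,5-dimethoxybenzaldehyde
Product: 2 2-bromo-3,5-dimethoxybenzaldehyde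
Conditions: NBS (1.05 equiv), MeCN, 0 °C to rt
Reagents that add atoms: N-bromosuccinimide, O=C1CCC(=O)N1Br
Why: Electrophilic aromatic bromination goes to C2, which is ortho/para to the two methoxy groups and less crowded than C4 between them; no stereocentre is formed.

Step 2
Reactants: 3 rac-2-(hex-5-en-1-yl)oxirane (1,2-epoxy-7-octene)
Product: 4 (2S)-2-(hex-5-en-1-yl)oxirane
Conditions: (S,S)-Co(salen) (0.5 mol %), AcOH, air; H2O (0.55 equiv), neat, 0 °C to rt, 16 h; distillation
Reagents that add atoms: none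
Why: In the Jacobsen hydrolytic kinetic resolution the (S,S)-Co(III) catalyst hydrolyses the (R)-epoxide far faster (krel > 100 for unbranched terminal epoxides), so (S)-4 is recovered in >99% ee and later becomes C2''.

Step 3
Reactants: 4 (2S)-2-(hex-5-en-1-yl)oxirane, 2 2-bromo-3,5-dimethoxybenzaldehyde
Product: 7 (1R)-1-(2-bromo-3,5-dimethoxyphenyl)-7-[(2S)-oxiran-2-yl]heptan-1-ol, via diethyl{6-[(2S)-oxiran-2-yl]hexyl}borane 5 (not isolated), via bis{6-[(2S)-oxiran-2-yl]hexyl}zinc 6 (not isolated)
Conditions: 4 (4 equiv), Et2BH (from BH3·SMe2 + 2 BEt3), Et2O, 0 °C to rt; Et2Zn, 0 °C, then vacuum; 2 (1 equiv), Ti(OiPr)4 (2 equiv), (1S,2S)-C6H10(NHTf)2 (8 mol %), PhMe, −20 °C, 12 h; H2O/aq. Rochelle salt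
Reagents that add atoms: none
Why: Anti-Markovnikov hydroboration, Knochel boron–zinc exchange and Ti/bis(triflamide)-catalysed enantioselective dialkylzinc addition leave the remote epoxide and the ArBr untouched because the dialkylzinc is salt-free and the temperature low, and the (1S,2S)-ligand delivers the alkyl group to the Re face of the aldehyde to set C3 as R (the (1R,2R)-ligand is known to give (S)-1-arylalkanols).

Step 4
Reactants: 8 acetone N,N-dimethylhydrazone, 9 (S)-propylene oxide, 7 (1R)-1-(2-bromo-3,5-dimethoxyphenyl)-7-[(2S)-oxiran-2-yl]heptan-1-ol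
Product: 16 (3R)-5,7-dimethoxy-3-{6-[(2S,5R,7S)-7-methyl-1,6-dioxaspiro[4.4]nonan-2-yl]hexyl}-2-benzofuran-1(3H)-one, via (2S)-5-(2,2-dimethylhydrazinylidene)hexan-2-ol 10 (not isolated), via (1R,8S,14S)-1-(2-bromo-3,5-dimethoxyphenyl)-11-(2,2-dimethylhydrazinylidene)pentadecane-1,8,14-triol 11 (not isolated), via {2-[(1R,8S,14S)-11-(2,2-dimethylhydrazinylidene)-1,8,14-trioxidopentadecyl]-4,6-dimethoxyphenyl}lithium trilithium salt 12 (not isolated), via 2-[(1R,8S,14S)-11-(2,2-dimethylhydrazinylidene)-1,8,14-trihydroxypentadecyl]-4,6-dimethoxybenzoic acid 13 (not isolated), via 2-[(1R,8S,14S)-1,8,14-trihydroxy-11-oxopentadecyl]-4,6-dimethoxybenzoic acid 14 (not isolated), via (3R)-5,7-dimethoxy-3-{6-[(2S,5S,7S)-7-methyl-1,6-dioxaspiro[4.4]nonan-2-yl]hexyl}-2-benzofuran-1(3H)-one 15 (not isolated)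
Conditions: (a) 8 (2.5 equiv), n-BuLi, THF, −78 to 0 °C; 9, 0 °C to rt; n-BuLi, −78 to 0 °C; (b) Li alkoxide of 7 (MeLi, 1.0 equiv, THF, −78 °C), 0 °C to rt, 12 h; (c) t-BuLi (2.2 equiv), −78 °C, 10 min; CO2 (g); (d) 3 M HCl, THF, rt, 6 h; (e) normal-phase HPLC takes out 16; the crude fraction holding 15 goes back, unpurified, into CSA (cat.), CH2Cl2, rt, and is re-injected (3 cycles)
Reagents that add atoms: carbon dioxide, O=C=O
Why: Corey–Enders azaenolate alkylation at the less substituted α-carbon opens each terminal epoxide at its CH2 with retention at C7'' and C2'', Li–Br exchange outruns hydrazone deprotonation at −78 °C so that CO2 installs C1, and acidification releases the seco acid 14, which folds as in the presumed biosynthesis by γ-lactonisation (the C3–O bond is untouched, so 3R is kept) and double dehydrative spiroketalisation, in which C5'' is under thermodynamic control because (Z,Z)-15 (5''S) and (E,E)-16 (5''R) interconvert in acid through the ring-opened oxocarbenium ion to a roughly 1:1 mixture, so that 16 is drawn off by HPLC while the stream holding 15 is returned to acid and converted further.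

## Compound list
1 | 3,5-dimethoxybenzaldehyde | COc1cc(OC)cc(C=O)c1 | starting material
2 | 2-bromo-3,5-dimethoxybenzaldehyde | COc1cc(OC)c(Br)c(C=O)c1 | intermediate
3 | rac-2-(hex-5-en-1-yl)oxirane | C=CCCCCC1CO1 | starting material
4 | (2S)-2-(hex-5-en-1-yl)oxirane | C=CCCCC[C@H]1CO1 | intermediate
5 | diethyl{6-[(2S)-oxiran-2-yl]hexyl}borane | CCB(CC)CCCCCC[C@H]1CO1 | intermediate (not isolated)
6 | bis{6-[(2S)-oxiran-2-yl]hexyl}zinc | [Zn](CCCCCC[C@H]1CO1)CCCCCC[C@H]1CO1 | intermediate (not isolated)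
7 | (1R)-1-(2-bromo-3,5-dimethoxyphenyl)-7-[(2S)-oxiran-2-yl]heptan-1-ol | COc1cc(OC)c(Br)c(c1)[C@@H](CCCCCC[C@H]1CO1)O | intermediate
8 | acetone N,N-dimethylhydrazone | CC(C)=NN(C)C | starting material
9 | (S)-propylene oxide | C[C@H]1CO1 | starting material
10 | (2S)-5-(2,2-dimethylhydrazinylidene)hexan-2-ol (in the flask as Li alkoxide, then C,O-dilithiated) | C[C@H](O)CCC(C)=NN(C)C | intermediate (not isolated)
11 | (1R,8S,14S)-1-(2-bromo-3,5-dimethoxyphenyl)-11-(2,2-dimethylhydrazinylidene)pentadecane-1,8,14-triol (in the flask as trilithium alkoxide) | COc1cc(OC)c(Br)c(c1)[C@@H](CCCCCC[C@H](O)CCC(CC[C@H](C)O)=NN(C)C)O | intermediate (not isolated)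
12 | aryllithium of 11, trilithium alkoxide | COc1cc(OC)c([Li])c(c1)[C@@H](CCCCCC[C@H](O[Li])CCC(CC[C@H](C)O[Li])=NN(C)C)O[Li] | intermediate (not isolated)
13 | 2-[(1R,8S,14S)-11-(2,2-dimethylhydrazinylidene)-1,8,14-trihydroxypentadecyl]-4,6-dimethoxybenzoic acid (in the flask as Li salt) | COc1cc(OC)c(C(=O)O)c(c1)[C@@H](CCCCCC[C@H](O)CCC(CC[C@H](C)O)=NN(C)C)O | intermediate (not isolated)
14 | 2-[(1R,8S,14S)-1,8,14-trihydroxy-11-oxopentadecyl]-4,6-dimethoxybenzoic acid (seco acid) | COc1cc(OC)c(C(=O)O)c(c1)[C@@H](CCCCCC[C@H](O)CCC(=O)CC[C@H](C)O)O | intermediate (not isolated)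
15 | (3R)-5,7-dimethoxy-3-{6-[(2S,5S,7S)-7-methyl-1,6-dioxaspiro[4.4]nonan-2-yl]hexyl}-2-benzofuran-1(3H)-one (Z,Z spiro epimer, in acid equilibrium with 16) | COc1cc(OC)c2c(c1)[C@@H](CCCCCC[C@H]1CC[C@]3(CC[C@H](C)O3)O1)OC2=O | intermediate (not isolated)
16 | (3R)-5,7-dimethoxy-3-{6-[(2S,5R,7S)-7-methyl-1,6-dioxaspiro[4.4]nonan-2-yl]hexyl}-2-benzofuran-1(3H)-one (E,E) | COc1cc(OC)c2c(c1)[C@@H](CCCCCC[C@H]1CC[C@@]3(CC[C@H](C)O3)O1)OC2=O | target

## Step count and risks
Total step count: 4.
Longest linear sequence: 3 (steps 2, 3 and 4; 3 → 4 → 7 → 16).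

**Step 4 (highest risk).** The second metalation may be incomplete. Protons may shuttle between azaenolates, although stray α-carboxylation is harmless because the β-keto acid loses CO2 in the acid stage. The aryllithium may be quenched before CO2 arrives. The roughly 1:1 pair 15/16 also needs a careful HPLC separation.

The fallback sets out from 7 and comes back at 16. Dilithiated 10 is alkylated with the alkoxide of 7 as before to give 11, but the flask is acidified directly, without the lithiation/CO2 stage. This gives (1R)-1-(2-bromo-3,5-dimethoxyphenyl)-7-[(2S,5RS,7S)-7-methyl-1,6-dioxaspiro[4.4]nonan-2-yl]heptan-1-ol F1. The lactone is then closed on its own by Pd-catalysed carbonylative lactonisation (Pd(OAc)2, dppf, CO 1 atm, K2CO3, DMF, 100 °C), so no organolithium ever meets the hydrazone. The resulting 15/16 mixture is separated by HPLC with the same acid recycle to deliver 16.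

**Step 3.** Et2BH or Ti(OiPr)4 may attack the epoxide, and the ortho-bromine may lower the ee.

The fallback sets out from 2 and comes back at 7, and it keeps the epoxide out of the organometallic chemistry. 1,7-Octadiene (5 equiv) is mono-hydroborated to diethyl(oct-7-en-1-yl)borane F2, which is exchanged with Et2Zn to bis(oct-7-en-1-yl)zinc F3. This reagent is added to 2 with the same Ti/(1S,2S)-bis(triflamide) catalyst to give (1R)-1-(2-bromo-3,5-dimethoxyphenyl)non-8-en-1-ol F4. mCPBA then gives the 1:1 epoxide mixture (1R)-1-(2-bromo-3,5-dimethoxyphenyl)-7-(oxiran-2-yl)heptan-1-ol F5. Hydrolytic kinetic resolution of this mixture with (S,S)-Co(salen) leaves 7.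

**Step 1.** The 4-bromo and dibromo by-products are hard to remove, and the aldehyde deactivates the ring.

The fallback sets out from 1 (with zinc reagent 6) and comes back at 7, and the bromine is introduced after the C–C bond is made. Reagent 6 is added to 1 under the conditions of step 3 to give (1R)-1-(3,5-dimethoxyphenyl)-7-[(2S)-oxiran-2-yl]heptan-1-ol F6, and the missing ortho substituent should also help the ee. NBS (1.0 equiv, NaHCO3, CH2Cl2, −20 to 0 °C) then brominates the more electron-rich ring ortho to the side chain to give 7.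

## Further compounds
F1 | step 4 | (1R)-1-(2-bromo-3,5-dimethoxyphenyl)-7-[(2S,5RS,7S)-7-methyl-1,6-dioxaspiro[4.4]nonan-2-yl]heptan-1-ol | COc1cc(OC)c(Br)c(c1)[C@@H](CCCCCC[C@H]1CCC3(CC[C@H](C)O3)O1)O
F2 | step 3 | diethyl(oct-7-en-1-yl)borane | CCB(CC)CCCCCCC=C
F3 | step 3 | bis(oct-7-en-1-yl)zinc | C=CCCCCCC[Zn]CCCCCCC=C
F4 | step 3 | (1R)-1-(2-bromo-3,5-dimethoxyphenyl)non-8-en-1-ol | COc1cc(OC)c(Br)c(c1)[C@@H](CCCCCCC=C)O
F5 | step 3 | (1R)-1-(2-bromo-3,5-dimethoxyphenyl)-7-(oxiran-2-yl)heptan-1-ol, 1:1 at the epoxide | COc1cc(OC)c(Br)c(c1)[C@@H](CCCCCCC1CO1)O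
F6 | step 1 | (1R)-1-(3,5-dimethoxyphenyl)-7-[(2S)-oxiran-2-yl]heptan-1-ol | COc1cc(OC)cc(c1)[C@@H](CCCCCC[C@H]1CO1)O
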